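**Plan**

- The target is a dimer of ligustilide (3-butylidene-4,5-dihydrophthalide; phthalide locants, primed for the second half). One cyclobutane joins C6 and C7 of a butenolide half to the ring-fusion carbons C3a' and C7a' of the other half, which becomes a [4.3.2]propellane γ-lactone. This four-membered ring between two identical C12 units is what allows assembly in one event.
- Retrosynthesis: the Z-butylidene of the conjugated half is traced to its E isomer, then the cyclobutane bonds C7–C3a' and C6–C7a' are cut together to give two molecules of (E)-ligustilide. The monomer is cut at C8–C9 (alkyl–alkenyl coupling), at O2–C3 together with C8–I (iodolactonisation) and at C3a–C3 (alkynylation of a dienyl triflate).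
- Forward: the cyclohexadiene carboxylate comes first (steps 1–3), the γ-lactone ring closes in step 5, the cyclobutane and with it the propellane close in the photodimerisation (step 7), and the last step only turns one double bond.
- Stereochemistry: the E enol lactone comes from anti iodolactonisation and a stereoretentive coupling. The four stereocentres (6S,7R,3a'S,7a'R) arise together in step 7: cis ring fusions from the ring alkenes, syn carbocycles and absolute sense from a chiral Lewis acid. The Z geometry of the conjugated half is the thermodynamic one and is set last.

Key step: step 7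

Remark: as the target is drawn, the butylidene of the propellane half is E (propyl trans to the ring oxygen) and that of the butenolide half is Z; the route is planned for exactly this geometry.

**Route**

Step 1
Reactants: 1 methyl 2-oxocyclohexane-1-carboxylate
Product: 4 methyl 6-oxocyclohex-1-ene-1-carboxylate, via α-phenylselanyl keto ester 2 (not isolated), via selenoxide 3 (not isolated)
Conditions: PhSeCl, pyridine, CH2Cl2, 0 °C; then 30% aq. H2O2, 0 °C to rt; product used at once
Reagents that add atoms: none
Why: α-selenenylation of the β-keto ester at its doubly activated carbon, oxidation and selenoxide syn-elimination should give the 2-carbomethoxy enone, the only β-hydrogens being those of the ring CH2, and no stereocentre is retained.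

Step 2
Reactants: 4 methyl 6-oxocyclohex-1-ene-1-carboxylate
Product: 5 methyl 2-{[(trifluoromethyl)sulfonyl]oxy}cyclohexa-1,5-diene-1-carboxylate
Conditions: Tf2O, 2,6-di-tert-butyl-4-methylpyridine, CH2Cl2, −78 °C to 0 °C
Reagents that add atoms: trifluoromethanesulfonic anhydride, O=S(=O)(OS(=O)(=O)C(F)(F)F)C(F)(F)F
Why: enol triflate formation from an enone by O-sulfonylation and γ-deprotonation (or directly through the hydrogen-bonded dienol tautomer) should give the thermodynamic conjugated dienyl triflate, which places the ring alkene on the ester-bearing carbon as ligustilide requires.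

Step 3
Reactants: 5 methyl 2-{[(trifluoromethyl)sulfonyl]oxy}cyclohexa-1,5-diene-1-carboxylate; 6 ethynyltrimethylsilane
Product: 7 methyl 2-[(trimethylsilyl)ethynyl]cyclohexa-1,5-diene-1-carboxylate
Conditions: PdCl2(PPh3)2 (3 mol %), CuI (6 mol %), Et3N, THF, rt
Reagents that add atoms: none
Why: Sonogashira coupling of an electron-poor β-(sulfonyloxy)acrylate-type alkenyl triflate with a terminal alkyne is a reliable sp2–sp coupling that leaves the ring diene untouched.

Step 4
Reactants: 7 methyl 2-[(trimethylsilyl)ethynyl]cyclohexa-1,5-diene-1-carboxylate
Product: 9 2-ethynylcyclohexa-1,5-diene-1-carboxylic acid, via methyl 2-ethynylcyclohexa-1,5-diene-1-carboxylate 8 (not isolated)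
Conditions: K2CO3 (cat.), MeOH, 0 °C; then LiOH, THF/H2O, 0 °C to rt; then 1 M HCl to pH 3
Reagents that add atoms: lithium hydroxide, [Li+].[OH-]
Why: methanolysis of the alkynyl–silicon bond followed by ester saponification is standard and should deliver the enynoic acid whose ring holds carboxyl and alkyne cis for lactonisation.

Step 5
Reactants: 9 2-ethynylcyclohexa-1,5-diene-1-carboxylic acid
Product: 10 (3E)-3-(iodomethylidene)-4,5-dihydro-2-benzofuran-1(3H)-one
Conditions: I2, NaHCO3, MeCN, 0 °C, dark
Reagents that add atoms: iodine, II
Why: iodolactonisation of the alkynoic acid by anti addition of carboxylate oxygen and iodine across the terminal alkyne in the 5-exo-dig mode (oxygen to the internal carbon) should give the iodoenol lactone with iodine trans to the ring oxygen, i.e. E.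

Step 6
Reactants: 10 (3E)-3-(iodomethylidene)-4,5-dihydro-2-benzofuran-1(3H)-one; 11 propylzinc bromide
Product: 12 (E)-ligustilide, (3E)-3-butylidene-4,5-dihydro-2-benzofuran-1(3H)-one
Conditions: [1,1'-bis(diphenylphosphino)ferrocene]PdCl2 (5 mol %), THF, 0 °C to rt, dark
Reagents that add atoms: none
Why: Negishi coupling of an alkenyl iodide with a primary alkylzinc halide proceeds with retention at the sp2 carbon, so propyl should take the place of iodine trans to the ring oxygen and give the E-butylidene lactone that direct cycloisomerisation of a pentynyl acid would not give.

Step 7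
Reactants: 12 (E)-ligustilide (two molecules, one for each half)
Product: 13 (3E,3'E,6S,7R,3a'S,7a'R)-dimer of 12: cyclobutane C6–C7–C3a'–C7a', H-6 and H-7 cis, the two cyclohexene rings syn across the cyclobutane and the propellane γ-lactone anti to the butenolide half, both butylidenes E
Conditions: 1:1 adduct of AlBr3 and 3,3-bis(3,5-dimethylphenyl)-1-(2,4,6-trifluorophenyl)tetrahydro-1H,3H-pyrrolo[1,2-c][1,3,2]oxazaborole (0.5 equiv, enantiomer giving the 6S,7R,3a'S,7a'R dimer), CH2Cl2 (0.05 M in 12), argon, −75 °C, 405 nm LED; Et3N quench at −75 °C
Reagents that add atoms: none
Why: Proposed new method: the Lewis acid binds the lactone carbonyl of half of the monomer, moves its absorption into the visible and gives, after intersystem crossing, an enone-type triplet that is attacked at C7a' by the nucleophilic diene terminus C6 of an unbound molecule, and the 1,4-biradical so formed (a pentadienyl-type radical C7–C7a–C3a–C3–C8 and a 2-oxyallyl radical C3a'–C3'–C8') collapses by C7–C3a' bond formation; the closest known reaction type is the enantioselective intermolecular [2+2] photocycloaddition of cyclic enones, and the intramolecular one of coumarins, catalysed by AlBr3-activated chiral oxazaborolidines. The cyclobutane is the one ring closed, by an intermolecular bond followed by four-membered radical recombination, and it creates at once the cyclohexene–cyclobutane fusion of one half and the [4.3.2]propellane of the other. Both fusions are necessarily cis (C6/C7 by addition to a ring alkene, C3a'/C7a' by the propellane), the syn arrangement of the two carbocycles should follow from approach of the unbound monomer over the carbocyclic side of the bound one, away from the bulky Lewis acid on the γ-lactone, and the absolute configuration from shielding of one enantiotopic face of the bound monomer by the catalyst, the enantiomer that delivers 13 being found in a first screen. The step needs site selectivity (C6=C7 of the ground-state partner, C3a'=C7a' of the excited one), head-to-tail regiochemistry and retention of the E geometry of the excited partner. Only the complex absorbs at 405 nm, C6=C7 is the sole disubstituted and least hindered alkene and its carbon C6 pairs with the α-carbon of the excited enone as in the usual head-to-tail rule for donor alkenes. The E-butylidene is expected to survive because excitation resides in the ring-locked enone and the 2-oxyallyl radical is configurationally stable at −75 °C, while the geometry of the ground-state half is corrected in step 8.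

Step 8
Reactants: 13 (3E,3'E,6S,7R,3a'S,7a'R)-dimer
Product: 14 target, (3Z,3'E,6S,7R,3a'S,7a'R)-dimer
Conditions: I2 (3 mol %), CH2Cl2, white light, rt, followed by 1H NMR; aq. Na2S2O3
Reagents that add atoms: none
Why: iodine-catalysed E-to-Z isomerisation of γ-alkylidenebutenolides should turn only the conjugated butylidene of the butenolide half into its more stable Z form, because reversible iodine-atom addition at C8 gives a delocalised allyl radical there while the isolated enol lactone of the propellane half offers no such stabilisation and should keep its E geometry, and the four stereocentres are not touched.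

**Compound list**

1 | methyl 2-oxocyclohexane-1-carboxylate | COC(=O)C1CCCCC1=O | starting material
2 | methyl 2-oxo-1-(phenylselanyl)cyclohexane-1-carboxylate (racemic) | COC(=O)C1([Se]c2ccccc2)CCCCC1=O | intermediate
3 | methyl 2-oxo-1-(phenylseleninyl)cyclohexane-1-carboxylate (stereoisomer mixture) | COC(=O)C1([Se](=O)c2ccccc2)CCCCC1=O | intermediate
4 | methyl 6-oxocyclohex-1-ene-1-carboxylate | COC(=O)C1=CCCCC1=O | intermediate
5 | methyl 2-{[(trifluoromethyl)sulfonyl]oxy}cyclohexa-1,5-diene-1-carboxylate | COC(=O)C1=C(OS(=O)(=O)C(F)(F)F)CCC=C1 | intermediate
6 | ethynyltrimethylsilane | C#C[Si](C)(C)C | starting material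
7 | methyl 2-[(trimethylsilyl)ethynyl]cyclohexa-1,5-diene-1-carboxylate | COC(=O)C1=C(C#C[Si](C)(C)C)CCC=C1 | intermediate
8 | methyl 2-ethynylcyclohexa-1,5-diene-1-carboxylate | COC(=O)C1=C(C#C)CCC=C1 | intermediate
9 | 2-ethynylcyclohexa-1,5-diene-1-carboxylic acid | OC(=O)C1=C(C#C)CCC=C1 | intermediate
10 | (3E)-3-(iodomethylidene)-4,5-dihydro-2-benzofuran-1(3H)-one | I/C=C1/OC(=O)C2=C1CCC=C2 | intermediate
11 | propylzinc bromide | CCC[Zn]Br | starting material
12 | (E)-ligustilide, (3E)-3-butylidene-4,5-dihydro-2-benzofuran-1(3H)-one | CCC/C=C1/OC(=O)C2=C1CCC=C2 | intermediate
13 | (3E,3'E,6S,7R,3a'S,7a'R)-ligustilide dimer with cyclobutane C6–C7–C3a'–C7a' (H-6/H-7 cis, carbocycles syn) | CCC/C=C1/OC(=O)C2=C1CC[C@H]1[C@@H]2[C@@]23CCC=C[C@@]12C(=O)O/C3=C/CCC | intermediate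
14 | (3Z,3'E,6S,7R,3a'S,7a'R)-ligustilide dimer with cyclobutane C6–C7–C3a'–C7a' (H-6/H-7 cis, carbocycles syn) | CCC/C=C1\OC(=O)C2=C1CC[C@H]1[C@@H]2[C@@]23CCC=C[C@@]12C(=O)O/C3=C/CCC | target

**Totals and risks**

Total steps: 8. Longest linear sequence: 8 steps (1 to 14).

Steps most likely to fail:

1. Step 7. The monomer has three alkenes, so other pairings may compete (cyclobutanes through the butylidene bonds, six-membered closure of the biradical). Torsion about C3'=C8' in the excited partner may erode the E geometry, and facial discrimination by the catalyst may be insufficient. Fallback with known chemistry, from 12 back to 13: triplet-sensitised photodimerisation of 12 without Lewis acid (thioxanthen-9-one, degassed CH2Cl2, 405 nm, −40 °C) should give the racemate, that is 13 together with the mirror-image (3E,3'E,6R,7S,3a'R,7a'S) dimer F1. The C6–C7–C3a'–C7a' cyclobutane is separated from isomeric dimers on silica, and 13 is then obtained by preparative HPLC on a cellulose tris(3,5-dimethylphenylcarbamate) phase.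

2. Step 8. Iodine atoms may also add reversibly to the strained E enol ether of the propellane half and relax it to Z, or equilibration of the conjugated half may stay incomplete. Fallback, from 5 and 12 directly to 14: the Z geometry is installed before the cycloaddition.
   - Sonogashira coupling of 5 with pent-1-yne (PdCl2(PPh3)2, CuI, Et3N) should give methyl 2-(pent-1-yn-1-yl)cyclohexa-1,5-diene-1-carboxylate F2.
   - Saponification (LiOH, then HCl) gives 2-(pent-1-yn-1-yl)cyclohexa-1,5-diene-1-carboxylic acid F3.
   - AgNO3-catalysed 5-exo-dig anti hydro-oxycyclisation (acetone, rt) gives (Z)-ligustilide F4.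
   - F4 is then used in excess as the ground-state partner under the conditions of step 7 with 12 as the limiting component, and 14 is separated from the Z,Z' and E,E' dimers that the statistical distribution of the Lewis acid will also produce.

3. Step 5. The carboxylate may close in the 6-endo mode to a 2-pyranone, or iodine may attack the ring diene. Fallback, from 9 back to 12, bypassing 10 and step 6:
   - The lithium salt of 9 is treated with allyl chloride and PdCl2(PhCN)2 (cat.) in THF. Anti oxypalladation followed by allyl transfer with retention should give (3E)-3-(but-3-en-1-ylidene)-4,5-dihydro-2-benzofuran-1(3H)-one F5.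
   - Diimide, generated from 2-nitrobenzenesulfonohydrazide and Et3N, should reduce only the monosubstituted vinyl group of F5 and give 12.

Further compounds
F1 | step 7 | (3E,3'E,6R,7S,3a'R,7a'S)-ligustilide dimer, enantiomer of 13 | CCC/C=C1/OC(=O)C2=C1CC[C@@H]1[C@H]2[C@]23CCC=C[C@]12C(=O)O/C3=C/CCC
F2 | step 8 | methyl 2-(pent-1-yn-1-yl)cyclohexa-1,5-diene-1-carboxylate | COC(=O)C1=C(C#CCCC)CCC=C1
F3 | step 8 | 2-(pent-1-yn-1-yl)cyclohexa-1,5-diene-1-carboxylic acid | OC(=O)C1=C(C#CCCC)CCC=C1
F4 | step 8 | (Z)-ligustilide, (3Z)-3-butylidene-4,5-dihydro-2-benzofuran-1(3H)-one | CCC/C=C1\OC(=O)C2=C1CCC=C2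
F5 | step 5 | (3E)-3-(but-3-en-1-ylidene)-4,5-dihydro-2-benzofuran-1(3H)-one | C=CC/C=C1/OC(=O)C2=C1CCC=C2
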